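Retrosynthesis first cuts the four O–CH3 bonds (the catechols travel as methyl ethers) and then the pyrrole N1–CH2 bond of the propyl linker, which gives the 3,4-diaryl-1H-pyrrole 18 and the 1-(3-chloropropyl)azecane 29.
The pyrrole has the same quinolin-5-yl group on C3 and on C4 and hydrogen on C2 and C5, the substitution that an azine ArCH2CH=N–N=CHCH2Ar hands on to a pyrrole, so it is cut at C3–C4 and N1–C5 back to the azine 13.
The azine is put together from the arylacetaldehyde 10 and its own hydrazone 12; 10 is traced through an ethoxyvinyl group to 5-bromo-6,7-dimethoxyquinoline 7, whose pyridine ring is opened at N1–C2 to a nitrocinnamaldehyde made from 2-bromoisovanillin.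
The azecane is cut at N1–C10 (sulfonamide alkylation) and at C4–C5 (copper-catalysed alkyl–alkyl coupling).
Forward, the rings arise in the order quinoline pyridine ring, pyrrole, azecane (separate branch); the two fragments are then joined and the ethers cleaved.
The only stereocentre (C3 of the azecane, S) is bought in (R)-3-bromo-2-methylpropan-1-ol: its CH2Br carbon becomes C4, its CH2OH carbon becomes C2, and no bond at the stereocentre is made or broken.

Key step: step 9

Remark: the ene-hydrazide geometry of 15 and the configuration of the two transient sp3 carbons of 16 are left undefined because both disappear on aromatisation; the aldehyde 10 and the hydrazone 12 are taken to be used crude on the day they are made; 31 is taken to be isolated as the neutral free base.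

Step 1
Reactants: 1 2-bromo-3-hydroxy-4-methoxybenzaldehyde (2-bromoisovanillin)
Product: 2 2-bromo-3,4-dimethoxybenzaldehyde
Conditions: MeI, K2CO3, DMF, rt
Reagents that add atoms: iodomethane, CI
Why: Williamson O-methylation of the only phenol, whose potassium salt is by far the best nucleophile present, so the aldehyde and the aryl bromide stay untouched.

Step 2
Reactants: 2 2-bromo-3,4-dimethoxybenzaldehyde
Product: 3 2-bromo-3,4-dimethoxy-6-nitrobenzaldehyde
Conditions: HNO3 (65%), AcOH, 0 to 15 °C, dark
Reagents that add atoms: nitric acid, O[N+](=O)[O-]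
Why: Electrophilic aromatic nitration should go to C6, para to the 3-methoxy group, just as veratraldehyde gives its 6-nitro derivative, because the 4-methoxy group that would direct to C5 is drained by conjugation with the para formyl group.

Step 3
Reactants: 3 2-bromo-3,4-dimethoxy-6-nitrobenzaldehyde; 4 (triphenylphosphoranylidene)acetaldehyde
Product: 5 (E)-3-(2-bromo-3,4-dimethoxy-6-nitrophenyl)prop-2-enal
Conditions: Ph3P=CHCHO (1.1 equiv), toluene, 80 °C
Reagents that add atoms: (triphenylphosphoranylidene)acetaldehyde 4, O=CC=P(c1ccccc1)(c1ccccc1)c1ccccc1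
Why: Wittig olefination with a stabilised ylide should give the E enal, and the electron-poor nitrobenzaldehyde is far more electrophilic than the product enal, which holds back a second homologation.

Step 4
Reactants: 5 (E)-3-(2-bromo-3,4-dimethoxy-6-nitrophenyl)prop-2-enal
Product: 7 5-bromo-6,7-dimethoxyquinoline, via aminocinnamaldehyde 6 (not isolated)
Conditions: Fe powder, AcOH/EtOH, 80 °C
Reagents that add atoms: none
Why: Béchamp-type reduction of the nitro group, acid-promoted E/Z equilibration of the enal and intramolecular imine condensation (Friedländer-type reductive cyclisation of an o-nitrocinnamaldehyde) should close the pyridine ring, and iron in acetic acid leaves the aryl bromide intact.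

Step 5
Reactants: 7 5-bromo-6,7-dimethoxyquinoline; 8 (E)-2-(2-ethoxyvinyl)-4,4,5,5-tetramethyl-1,3,2-dioxaborolane
Product: 9 5-[(E)-2-ethoxyvinyl]-6,7-dimethoxyquinoline
Conditions: Pd(OAc)2 (5 mol %), SPhos (10 mol %), K3PO4, dioxane/H2O, 90 °C
Reagents that add atoms: (E)-2-(2-ethoxyvinyl)-4,4,5,5-tetramethyl-1,3,2-dioxaborolane 8, CCO/C=C/B1OC(C)(C)C(C)(C)O1
Why: Suzuki–Miyaura coupling, in which the bulky electron-rich biarylphosphine lets zerovalent palladium insert into the doubly flanked C5–Br bond and the vinyl boronate transfers the masked acetaldehyde unit with retention of its E geometry.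

Step 6
Reactants: 9 5-[(E)-2-ethoxyvinyl]-6,7-dimethoxyquinoline
Product: 10 (6,7-dimethoxyquinolin-5-yl)acetaldehyde
Conditions: 2 M aq. HCl, THF, 40 °C; aq. NaHCO3 to pH 7–8, extraction (CH2Cl2), used crude at once
Reagents that add atoms: water, O
Why: Acid-catalysed hydrolysis of the enol ether (C-protonation, hydration of the oxocarbenium ion and loss of ethanol from the hemiacetal) should unmask the arylacetaldehyde, which is neutralised, extracted and carried on without purification because arylacetaldehydes self-condense on standing.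

Step 7
Reactants: 10 (6,7-dimethoxyquinolin-5-yl)acetaldehyde; 11 hydrazine (used as the hydrate)
Product: 12 (E)-[2-(6,7-dimethoxyquinolin-5-yl)ethylidene]hydrazine
Conditions: N2H4·H2O (10 equiv), EtOH, 0 °C, slow addition of 10 (half of the batch from step 6); concentration, extraction (CH2Cl2), used crude
Reagents that add atoms: hydrazine 11, NN
Why: Hydrazone formation by carbonyl condensation, in which slow addition of the aldehyde to a large excess of hydrazine keeps the hydrazone from meeting a second aldehyde molecule, so the E mono-hydrazone should form instead of the azine.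

Step 8
Reactants: 12 (E)-[2-(6,7-dimethoxyquinolin-5-yl)ethylidene]hydrazine; 10 (6,7-dimethoxyquinolin-5-yl)acetaldehyde
Product: 13 (E,E)-1,2-bis[2-(6,7-dimethoxyquinolin-5-yl)ethylidene]hydrazine
Conditions: 10 (1.0 equiv, second half of the batch), AcOH (cat.), EtOH, 0 °C to rt; azine collected by filtration
Reagents that add atoms: none
Why: Azine formation by condensation of the hydrazone NH2 group with the second aldehyde molecule should give the thermodynamically preferred E,E isomer, and any disproportionation of the hydrazone leads to the same symmetric azine, so scrambling cannot give a wrong product.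

Step 9
Reactants: 13 (E,E)-1,2-bis[2-(6,7-dimethoxyquinolin-5-yl)ethylidene]hydrazine; 14 benzoyl chloride
Product: 17 1-benzoyl-3,4-bis(6,7-dimethoxyquinolin-5-yl)pyrrole, via bis(ene-hydrazide) 15 (not isolated), via bis(N-benzoylimine) 16 (not isolated)
Conditions: BzCl (3 equiv), pyridine, 170 °C (sealed vessel, microwave)
Reagents that add atoms: benzoyl chloride 14, O=C(Cl)c1ccccc1
Why: Twofold N-benzoylation of the azine with loss of the two benzylic α-protons gives the bis(ene-hydrazide) 15, in which the N–N bond is the central bond of a 1,5-diene, and a thermal [3,3]-sigmatropic (3,4-diaza-Cope) shift cleaves this weak bond while it joins the two benzylic carbons as pyrrole C3–C4, giving the bis(N-benzoylimine) 16. The closest known reaction is the Piloty–Robinson pyrrole synthesis in its aroyl chloride/pyridine variant, a relative of the rearrangement step of the Fischer indole synthesis. The pyrrole ring then closes by 5-exo-trig attack of one acylamino nitrogen (after tautomerisation to the enamide) on the carbon of the other N-acylimine, which forms N1–C5, and expulsion of benzamide aromatises the ring. No stereocentre results, because the two sp3 carbons of 16 become sp2 again on aromatisation. The only selectivity required is the direction of ene-hydrazide formation, and the substrate settles it: the azine is symmetric, each arm has one α-position only, and that position is benzylic to the quinoline, so the styrene-like tautomer is the favoured one. Because the hindered C3–C4 bond arises intramolecularly in a six-membered transition state, no bimolecular coupling between two crowded partners is needed, and the excess of benzoyl chloride allows for reversible acylation of the quinoline nitrogens.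

Step 10
Reactants: 17 1-benzoyl-3,4-bis(6,7-dimethoxyquinolin-5-yl)pyrrole
Product: 18 3,4-bis(6,7-dimethoxyquinolin-5-yl)-1H-pyrrole
Conditions: 2 M aq. NaOH, MeOH/THF, rt
Reagents that add atoms: none
Why: Saponification of an N-acylpyrrole, an activated amide because the nitrogen lone pair belongs to the aromatic sextet, so hydroxide should remove the benzoyl group under conditions that leave the aryl methyl ethers alone.

Step 11
Reactants: 19 (R)-3-bromo-2-methylpropan-1-ol; 20 (6-bromohexyloxy)(tert-butyl)dimethylsilane
Product: 22 (S)-9-(tert-butyldimethylsilyloxy)-2-methylnonan-1-ol, via Grignard reagent 21 (not isolated)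
Conditions: 20, Mg, THF, 45 °C; 19, MeMgBr (1.0 equiv), THF, −78 °C; then 21 (1.5 equiv), Li2CuCl4 (3 mol %), −78 °C to rt
Reagents that add atoms: (6-bromohexyloxy)(tert-butyl)dimethylsilane 20, CC(C)(C)[Si](C)(C)OCCCCCCBr
Why: Copper-catalysed Kochi-type sp3–sp3 coupling of an alkyl Grignard reagent with a primary bromide, run on the magnesium alkoxide of the bromo alcohol so that no protecting group is needed; the stereocentre lies one carbon from the reacting CH2Br and is carried through unchanged (the descriptor turns from R to S only because the substituent ranking changes).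

Step 12
Reactants: 22 (S)-9-(tert-butyldimethylsilyloxy)-2-methylnonan-1-ol; 23 tert-butyl N-(2-nitrophenylsulfonyl)carbamate
Product: 24 tert-butyl N-[(S)-9-(tert-butyldimethylsilyloxy)-2-methylnonyl]-N-(2-nitrophenylsulfonyl)carbamate
Conditions: PPh3, DIAD, THF, 0 °C to rt
Reagents that add atoms: tert-butyl N-(2-nitrophenylsulfonyl)carbamate 23, CC(C)(C)OC(=O)NS(=O)(=O)c1ccccc1[N+](=O)[O-]
Why: Mitsunobu N-alkylation (Fukuyama variant) of the acidic Boc-sulfonamide by the primary alcohol should place exactly one alkyl group on nitrogen without touching the silyl ether or the β-stereocentre.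

Step 13
Reactants: 24 tert-butyl N-[(S)-9-(tert-butyldimethylsilyloxy)-2-methylnonyl]-N-(2-nitrophenylsulfonyl)carbamate
Product: 25 N-[(S)-9-hydroxy-2-methylnonyl]-2-nitrobenzenesulfonamide
Conditions: HCl (3 M in MeOH), rt
Reagents that add atoms: none
Why: Acidolysis should remove the Boc group from the sulfonyl carbamate and methanolyse the primary silyl ether in the same pot, while the nitrobenzenesulfonamide is stable to acid.

Step 14
Reactants: 25 N-[(S)-9-hydroxy-2-methylnonyl]-2-nitrobenzenesulfonamide
Product: 26 (S)-3-methyl-1-(2-nitrophenylsulfonyl)azecane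
Conditions: PPh3, DIAD, toluene/THF, rt, slow addition (final ca. 5 mM)
Reagents that add atoms: none
Why: Intramolecular Fukuyama–Mitsunobu alkylation, a method established for eight- to ten-membered cyclic sulfonamides, in which the acidic sulfonamide NH is alkylated by the unbranched primary C10 carbinol under high dilution, the closure being placed at the chain end remote from the methyl branch to avoid a hindered SN2 centre.

Step 15
Reactants: 26 (S)-3-methyl-1-(2-nitrophenylsulfonyl)azecane
Product: 27 (S)-3-methylazecane
Conditions: PhSH, K2CO3, MeCN, 50 °C; acid–base extraction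
Reagents that add atoms: none
Why: Fukuyama denosylation, in which thiolate adds to the nitroarene to give a Meisenheimer adduct that collapses with loss of SO2, should free the secondary amine without touching any ring bond.

Step 16
Reactants: 27 (S)-3-methylazecane; 28 1-bromo-3-chloropropane
Product: 29 (S)-1-(3-chloropropyl)-3-methylazecane
Conditions: 28 (3 equiv), K2CO3, MeCN, rt; used without storage
Reagents that add atoms: 1-bromo-3-chloropropane 28, ClCCCBr
Why: SN2 N-alkylation in which bromide leaves far faster than chloride, so the secondary amine should be monoalkylated at the bromine-bearing carbon and the chloride kept for the fragment union.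

Step 17
Reactants: 18 3,4-bis(6,7-dimethoxyquinolin-5-yl)-1H-pyrrole; 29 (S)-1-(3-chloropropyl)-3-methylazecane
Product: 30 5,5'-{1-[3-((S)-3-methylazecan-1-yl)propyl]pyrrole-3,4-diyl}bis(6,7-dimethoxyquinoline)
Conditions: NaH, DMF, 0 °C; then 29, NaI (cat.), 60 °C
Reagents that add atoms: none
Why: SN2 N-alkylation of the sodium pyrrolide with iodide catalysis should be clean because the anion is by far the strongest nucleophile present, the pyrrole α-carbons are shielded by the aryl groups, and the neutral quinoline nitrogens do not compete for a primary alkyl chloride.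

Step 18
Reactants: 30 5,5'-{1-[3-((S)-3-methylazecan-1-yl)propyl]pyrrole-3,4-diyl}bis(6,7-dimethoxyquinoline)
Product: 31 target
Conditions: BBr3 (12 equiv), CH2Cl2, −78 °C to rt; H2O, then aq. NaHCO3 to pH 7–8, under Ar
Reagents that add atoms: none
Why: Lewis-acid cleavage of aryl methyl ethers by BBr3 (bromide attacks the methyl group of the boron-complexed ether) should free all four phenols, the excess reagent covering the three basic nitrogens, and the remote stereocentre is unaffected.

Compound list
1 | 2-bromo-3-hydroxy-4-methoxybenzaldehyde (2-bromoisovanillin) | COc1ccc(C=O)c(Br)c1O | starting material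
2 | 2-bromo-3,4-dimethoxybenzaldehyde | COc1ccc(C=O)c(Br)c1OC | intermediate
3 | 2-bromo-3,4-dimethoxy-6-nitrobenzaldehyde | COc1cc([N+](=O)[O-])c(C=O)c(Br)c1OC | intermediate
4 | (triphenylphosphoranylidene)acetaldehyde | O=CC=P(c1ccccc1)(c1ccccc1)c1ccccc1 | starting material
5 | (E)-3-(2-bromo-3,4-dimethoxy-6-nitrophenyl)prop-2-enal | COc1cc([N+](=O)[O-])c(/C=C/C=O)c(Br)c1OC | intermediate
6 | (E)-3-(6-amino-2-bromo-3,4-dimethoxyphenyl)prop-2-enal (not isolated) | COc1cc(N)c(/C=C/C=O)c(Br)c1OC | intermediate
7 | 5-bromo-6,7-dimethoxyquinoline | COc1cc2ncccc2c(Br)c1OC | intermediate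
8 | (E)-2-(2-ethoxyvinyl)-4,4,5,5-tetramethyl-1,3,2-dioxaborolane | CCO/C=C/B1OC(C)(C)C(C)(C)O1 | starting material
9 | 5-[(E)-2-ethoxyvinyl]-6,7-dimethoxyquinoline | CCO/C=C/c1c(OC)c(OC)cc2ncccc12 | intermediate
10 | (6,7-dimethoxyquinolin-5-yl)acetaldehyde | O=CCc1c(OC)c(OC)cc2ncccc12 | intermediate
11 | hydrazine (used as the hydrate) | NN | starting material
12 | (E)-[2-(6,7-dimethoxyquinolin-5-yl)ethylidene]hydrazine | N/N=C/Cc1c(OC)c(OC)cc2ncccc12 | intermediate
13 | (E,E)-1,2-bis[2-(6,7-dimethoxyquinolin-5-yl)ethylidene]hydrazine | COc1cc2ncccc2c(C/C=N/N=C/Cc2c(OC)c(OC)cc3ncccc23)c1OC | intermediate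
14 | benzoyl chloride | O=C(Cl)c1ccccc1 | starting material
15 | N,N'-dibenzoyl-N,N'-bis[2-(6,7-dimethoxyquinolin-5-yl)ethenyl]hydrazine (not isolated) | O=C(c1ccccc1)N(C=Cc1c(OC)c(OC)cc2ncccc12)N(C=Cc1c(OC)c(OC)cc2ncccc12)C(=O)c1ccccc1 | intermediate
16 | N,N'-[2,3-bis(6,7-dimethoxyquinolin-5-yl)butane-1,4-diylidene]dibenzamide (not isolated) | O=C(N=CC(c1c(OC)c(OC)cc2ncccc12)C(C=NC(=O)c1ccccc1)c1c(OC)c(OC)cc2ncccc12)c1ccccc1 | intermediate
17 | 1-benzoyl-3,4-bis(6,7-dimethoxyquinolin-5-yl)pyrrole | O=C(c1ccccc1)n1cc(-c2c(OC)c(OC)cc3ncccc23)c(-c2c(OC)c(OC)cc3ncccc23)c1 | intermediate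
18 | 3,4-bis(6,7-dimethoxyquinolin-5-yl)-1H-pyrrole | COc1cc2ncccc2c(-c2c[nH]cc2-c2c(OC)c(OC)cc3ncccc23)c1OC | intermediate
19 | (R)-3-bromo-2-methylpropan-1-ol | C[C@H](CO)CBr | starting material
20 | (6-bromohexyloxy)(tert-butyl)dimethylsilane | CC(C)(C)[Si](C)(C)OCCCCCCBr | starting material
21 | [6-(tert-butyldimethylsilyloxy)hexyl]magnesium bromide (not isolated) | CC(C)(C)[Si](C)(C)OCCCCCC[Mg]Br | intermediate
22 | (S)-9-(tert-butyldimethylsilyloxy)-2-methylnonan-1-ol | C[C@H](CO)CCCCCCCO[Si](C)(C)C(C)(C)C | intermediate
23 | tert-butyl N-(2-nitrophenylsulfonyl)carbamate | CC(C)(C)OC(=O)NS(=O)(=O)c1ccccc1[N+](=O)[O-] | starting material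
24 | tert-butyl N-[(S)-9-(tert-butyldimethylsilyloxy)-2-methylnonyl]-N-(2-nitrophenylsulfonyl)carbamate | C[C@H](CN(C(=O)OC(C)(C)C)S(=O)(=O)c1ccccc1[N+](=O)[O-])CCCCCCCO[Si](C)(C)C(C)(C)C | intermediate
25 | N-[(S)-9-hydroxy-2-methylnonyl]-2-nitrobenzenesulfonamide | C[C@H](CNS(=O)(=O)c1ccccc1[N+](=O)[O-])CCCCCCCO | intermediate
26 | (S)-3-methyl-1-(2-nitrophenylsulfonyl)azecane | C[C@H]1CCCCCCCN(S(=O)(=O)c2ccccc2[N+](=O)[O-])C1 | intermediate
27 | (S)-3-methylazecane | C[C@H]1CCCCCCCNC1 | intermediate
28 | 1-bromo-3-chloropropane | ClCCCBr | starting material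
29 | (S)-1-(3-chloropropyl)-3-methylazecane | C[C@H]1CCCCCCCN(CCCCl)C1 | intermediate
30 | 5,5'-{1-[3-((S)-3-methylazecan-1-yl)propyl]pyrrole-3,4-diyl}bis(6,7-dimethoxyquinoline) | C[C@H]1CCCCCCCN(CCCn2cc(-c3c(OC)c(OC)cc4ncccc34)c(-c3c(OC)c(OC)cc4ncccc34)c2)C1 | intermediate
31 | 5,5'-{1-[3-((S)-3-methylazecan-1-yl)propyl]pyrrole-3,4-diyl}bis(quinoline-6,7-diol) | C[C@H]1CCCCCCCN(CCCn2cc(-c3c(O)c(O)cc4ncccc34)c(-c3c(O)c(O)cc4ncccc34)c2)C1 | target

Total step count: 18.
Longest linear sequence: 12 steps (steps 1–10, 17 and 18, from 1 to 31); the azecane branch (steps 11–16) has six steps before the union.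

Steps most likely to fail

Step 9. The risk is that the azine is not fully converted into the bis(ene-hydrazide), because benzoyl chloride and the liberated acid are taken up by the quinoline nitrogens. The crowded diaryl system may also decompose thermally before the sigmatropic shift and ring closure are complete. The fallback uses known chemistry, sets out from 7 and returns at 18. It gives up the azine and makes the two aryl–pyrrole bonds one after the other instead of the C3–C4 bond. Miyaura borylation of 7 (B2pin2, PdCl2(dppf), KOAc, dioxane, 90 °C) would give 6,7-dimethoxy-5-(4,4,5,5-tetramethyl-1,3,2-dioxaborolan-2-yl)quinoline F1. Twofold Suzuki–Miyaura coupling of F1 with commercial 3,4-dibromo-1-(triisopropylsilyl)pyrrole (Pd(OAc)2, SPhos, K3PO4, toluene/H2O, 100 °C) would give 3,4-bis(6,7-dimethoxyquinolin-5-yl)-1-(triisopropylsilyl)pyrrole F2. TBAF in THF would then remove the silyl group and deliver 18.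

Step 14. The risk is that intermolecular alkylation (oligomerisation) outruns the entropically and transannularly disfavoured ten-membered ring closure. The fallback closes the ring through a C=C bond instead of the N–C bond; it sets out from 19 and returns at 26. Coupling of the magnesium alkoxide of 19 with allylmagnesium bromide (Li2CuCl4 cat., THF) would give (S)-2-methylhex-5-en-1-ol F3. Pent-4-en-1-amine and 2-nitrobenzenesulfonyl chloride (Et3N, CH2Cl2) would give 2-nitro-N-(pent-4-en-1-yl)benzenesulfonamide F4. Mitsunobu alkylation of F4 with F3 (PPh3, DIAD, THF) would give the diene N-[(S)-2-methylhex-5-en-1-yl]-2-nitro-N-(pent-4-en-1-yl)benzenesulfonamide F5. Ring-closing metathesis of F5 (second-generation Grubbs catalyst RuCl2(=CHPh)(PCy3)(H2IMes), CH2Cl2, 40 °C, ca. 2 mM) would give (S)-3-methyl-1-(2-nitrophenylsulfonyl)-1,2,3,4,5,8,9,10-octahydroazecine F6 as an E/Z mixture. Diimide reduction of F6 (TsNHNH2, NaOAc, DME/H2O, reflux), which spares the nitro group, would then give 26.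

Step 2. The risk is that nitration at C5 (ortho to the 4-methoxy group) or ipso attack at the bromine-bearing carbon competes with attack at C6. The fallback changes the order so that a free hydroxyl controls the position; it sets out from 1 and returns at 3. Nitration of 1 itself (HNO3, AcOH, 0 °C) would be directed by the hydroxyl group, whose two ortho positions carry bromine and methoxy, so only the para position C6 is open. This would give 2-bromo-3-hydroxy-4-methoxy-6-nitrobenzaldehyde F7. O-Methylation of F7 (MeI, K2CO3, DMF) then gives 3.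

Further compounds
F1 | step 9 | 6,7-dimethoxy-5-(4,4,5,5-tetramethyl-1,3,2-dioxaborolan-2-yl)quinoline | COc1cc2ncccc2c(B2OC(C)(C)C(C)(C)O2)c1OC
F2 | step 9 | 3,4-bis(6,7-dimethoxyquinolin-5-yl)-1-(triisopropylsilyl)pyrrole | COc1cc2ncccc2c(-c2cn([Si](C(C)C)(C(C)C)C(C)C)cc2-c2c(OC)c(OC)cc3ncccc23)c1OC
F3 | step 14 | (S)-2-methylhex-5-en-1-ol | C[C@H](CO)CCC=C
F4 | step 14 | 2-nitro-N-(pent-4-en-1-yl)benzenesulfonamide | C=CCCCNS(=O)(=O)c1ccccc1[N+](=O)[O-]
F5 | step 14 | N-[(S)-2-methylhex-5-en-1-yl]-2-nitro-N-(pent-4-en-1-yl)benzenesulfonamide | C[C@H](CN(CCCC=C)S(=O)(=O)c1ccccc1[N+](=O)[O-])CCC=C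
F6 | step 14 | (S)-3-methyl-1-(2-nitrophenylsulfonyl)-1,2,3,4,5,8,9,10-octahydroazecine (E/Z mixture) | C[C@H]1CCC=CCCCN(S(=O)(=O)c2ccccc2[N+](=O)[O-])C1
F7 | step 2 | 2-bromo-3-hydroxy-4-methoxy-6-nitrobenzaldehyde | COc1cc([N+](=O)[O-])c(C=O)c(Br)c1O
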